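**Assumptions:** The SMILES gives all three stereocentres as S (CIP). The chain is 12-phenyldodecyl, (CH2)12Ph. L-Malate supplies the secondary stereocentre. A chelation-controlled allylation sets the quaternary lactone carbon. The last ring closure sets the remaining quaternary ether carbon.

## Retrosynthetic overview
- The target is a cis-fused THF–γ-butyrolactone. The THF ring is closed last, by acid-mediated cyclodehydration of the Ce–OH onto the tertiary Ca–OH (Ca = the THF carbon bearing Me and the chain). This sets Ca.
- The Ca carbinol comes from addition of a 12-phenyldodecyl organocerium to a methyl ketone. That ketone comes from Wacker oxidation of a γ-allyl lactone.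
- The γ-allyl-γ-methyl-β-OBn lactone comes from chelation-controlled allylation of an α-OBn methyl ketone, with spontaneous lactonisation. This ketone is made from (S)-dimethyl malate, which carries the Ce stereocentre.
- Ring order: the lactone is formed in Step 6 and the THF ring in Step 10.

## Route

**Step 1**
Reactants: 1, 1,12-dibromododecane
Product: 2, (12-bromododecyl)benzene
Conditions: PhMgBr, Li2CuCl4 (cat.), THF, 0 °C→rt; 3 equiv of 1
Reagents that add atoms: phenylmagnesium bromide, Br[Mg]c1ccccc1
Why: Cu-catalysed Grignard–alkyl bromide cross-coupling attaches one phenyl. Excess dibromide suppresses double arylation.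

**Step 2**
Reactants: 2
Product: 3, 12-phenyldodecylmagnesium bromide
Conditions: Mg turnings, THF, 50 °C
Reagents that add atoms: magnesium, [Mg]
Why: Standard Grignard formation gives the chain nucleophile used in Step 8.

**Step 3**
Reactants: 4, dimethyl (S)-malate
Product: 5, dimethyl (S)-2-(benzyloxy)succinate
Conditions: BnOC(=NH)CCl3, TfOH (cat.), CH2Cl2/cyclohexane, rt
Reagents that add atoms: benzyl 2,2,2-trichloroacetimidate, N=C(OCc1ccccc1)C(Cl)(Cl)Cl
Why: Acid-catalysed imidate benzylation protects the OH under non-basic conditions, so the β-alkoxy ester does not eliminate. The stereocentre is untouched.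

**Step 4**
Reactants: 5
Product: 6, methyl (S)-3-(benzyloxy)-4-[methoxy(methyl)amino]-4-oxobutanoate
Conditions: MeNHOMe·HCl, iPrMgCl, THF, −20→0 °C
Reagents that add atoms: N,O-dimethylhydroxylamine hydrochloride, CONC.Cl
Why: The α-ester is the more electrophilic one, and the OBn oxygen directs the magnesium amide. This should give the α-Weinreb amide selectively (weakest assumption in the early route). The stereocentre is unchanged.

**Step 5**
Reactants: 6
Product: 7, methyl (S)-3-(benzyloxy)-4-oxopentanoate
Conditions: MeMgBr (1.1 equiv), THF, −78→−20 °C; use crude
Reagents that add atoms: methylmagnesium bromide, C[Mg]Br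
Why: Weinreb ketone synthesis stops at the methyl ketone through the stable chelated intermediate.

**Step 6**
Reactants: 7
Product: 8, (4S,5S)-5-allyl-4-(benzyloxy)-5-methyldihydrofuran-2(3H)-one
Conditions: allylMgBr, MgBr2·OEt2, CH2Cl2/Et2O, −78 °C; then aq. NH4Cl and cat. TsOH, rt
Reagents that add atoms: allylmagnesium bromide, C=CC[Mg]Br
Why: Cram-chelate addition to the α-OBn ketone puts allyl on the face carrying H, not CH2CO2Me. This sets the quaternary carbon Cc as S. The tertiary alkoxide then closes onto the methyl ester to give the γ-lactone, so the lactone ring forms here.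

**Step 7**
Reactants: 8
Product: 9, (4S,5S)-4-(benzyloxy)-5-methyl-5-(2-oxopropyl)dihydrofuran-2(3H)-one
Conditions: PdCl2 (cat.), CuCl, O2, DMF/H2O, rt
Reagents that add atoms: water, O (the ketone oxygen comes from water; O2 is the terminal oxidant)
Why: Wacker oxidation gives the Markovnikov methyl ketone from the terminal alkene. The benzyl ether and lactone survive, and no stereocentre is touched.

**Step 8**
Reactants: 9, 3
Product: 10, (4S,5S)-4-(benzyloxy)-5-[2-hydroxy-2-methyl-14-phenyltetradecyl]-5-methyl-lactone (Ca as an epimeric mixture), i.e. 5-(2-hydroxy-2-methyltetradecyl chain bearing terminal phenyl)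
Conditions: 3 (2.5 equiv) and anhydrous CeCl3 (2.5 equiv), THF, −78 °C
Reagents that add atoms: none beyond reactant 3
Why: The organocerium is weakly basic and chemoselective for the ketone over the hindered tertiary lactone. It also limits enolisation and E1cB opening of the β-acyloxy ketone. Ca is left unselective, because the next step converges both epimers through the same cation.

**Step 9**
Reactants: 10
Product: 11, (4S,5S)-4-hydroxy-5-(2-hydroxy-2-methyl-14-phenyltetradecyl)-5-methyl-lactone
Conditions: H2 (1 atm), Pd/C, EtOAc, rt
Reagents that add atoms: none
Why: Hydrogenolysis removes the O-benzyl group. The phenyl ring of the chain and the lactone are stable to these conditions, and Ce and Cc are not affected.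

**Step 10**
Reactants: 11
Product: 12, plakortone L
Conditions: TsOH (cat.), PhMe, 80 °C
Reagents that add atoms: none
Why: Acid ionises the tertiary Ca–OH, or dehydrates it to the alkene and reprotonates it. The Ce–OH then closes 5-exo-trig. Ce–O and Cc–CH2 are already cis on the lactone ring, so the fusion is necessarily cis and Ce and Cc are fixed. Ca is set by the preference for the chain on the convex face and Me on the concave face, next to the lactone. The minor Ca epimer is removed by chromatography. If the β-OH eliminates to the butenolide, oxa-Michael re-addition gives the same cis-fused product.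

## Checks
- The target is a cis-fused 5,5 bicycle (THF plus γ-lactone) with Me/chain on Ca, Me on the ring-fusion carbon Cc, and CIP descriptors (S,S,S).
- Compound 8 has the same Cc/Ce spatial arrangement and priority order as the target, so both centres are S.
- Formulas balance: 10 is C33H48O4, 11 is C26H42O4, and 12 is C26H40O3 (11 minus H2O).

## Compound list
1 | 1,12-dibromododecane | BrCCCCCCCCCCCCBr | starting material
2 | (12-bromododecyl)benzene | BrCCCCCCCCCCCCc1ccccc1 | intermediate
3 | 12-phenyldodecylmagnesium bromide | [Mg](Br)CCCCCCCCCCCCc1ccccc1 | intermediate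
4 | dimethyl (S)-malate | COC(=O)C[C@H](O)C(=O)OC | starting material
5 | dimethyl (S)-2-(benzyloxy)succinate | COC(=O)C[C@H](OCc1ccccc1)C(=O)OC | intermediate
6 | Weinreb amide of 5 (α-amide) | COC(=O)C[C@H](OCc1ccccc1)C(=O)N(C)OC | intermediate
7 | methyl (S)-3-(benzyloxy)-4-oxopentanoate | COC(=O)C[C@H](OCc1ccccc1)C(C)=O | intermediate
8 | (4S,5S)-5-allyl-4-(benzyloxy)-5-methyl-γ-butyrolactone | C=CC[C@]1(C)OC(=O)C[C@@H]1OCc1ccccc1 | intermediate
9 | (4S,5S)-4-(benzyloxy)-5-methyl-5-(2-oxopropyl)-γ-butyrolactone | CC(=O)C[C@]1(C)OC(=O)C[C@@H]1OCc1ccccc1 | intermediate
10 | tertiary carbinol (Ca epimeric mixture) | CC(O)(CCCCCCCCCCCCc1ccccc1)C[C@]1(C)OC(=O)C[C@@H]1OCc1ccccc1 | intermediate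
11 | diol lactone | CC(O)(CCCCCCCCCCCCc1ccccc1)C[C@]1(C)OC(=O)C[C@@H]1O | intermediate
12 | plakortone L | C[C@]1(CCCCCCCCCCCCc2ccccc2)C[C@]2(C)OC(=O)C[C@@H]2O1 | target

**Total steps:** 10. **Longest linear sequence:** 8 (Steps 3–10).

## Three steps most likely to fail
1. **Step 6, chelation-controlled allylation.** The diastereoselectivity may be low, or the α-OBn β-ester may undergo E1cB loss of BnOH. Fallback: set Cc and Ce together by Sharpless asymmetric dihydroxylation of ethyl (E)-4-methylhepta-3,6-dienoate, then lactonise the diol.
2. **Step 8, organocerium addition to the β-acyloxy ketone.** Enolisation can open the lactone by E1cB. Fallback: use a di-tert-butyl malate analogue so allylation does not lactonise, then do the Wacker oxidation and chain addition on the open hydroxy ester and lactonise with acid at the end.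
3. **Step 10, Ca selectivity and elimination.** The Ca diastereoselectivity may be poor, and tertiary-alcohol elimination competes. Fallback: after Step 7, hydrogenolyse to the bicyclic hemiketal and allylate the oxocarbenium from the convex face (allylTMS, BF3·OEt2). Then do cross-metathesis with 10-phenyldec-1-ene and hydrogenate the alkene.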